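**Plan**
- Retrosynthesis: the O-methyl group is removed first, then the aryl C–C(=O) bond of the 12-membered benzoate lactone is cut. The enabling feature is the phenol oxygen (the later OMe oxygen) on the ring carbon directly beside the carbonyl-bearing ring carbon: the carbonyl can be parked on this oxygen as a 14-membered aryl alkyl carbonate (temporary ring) and moved O→C by a photo-Fries shift.
- Next cuts: the two carbonate C–O bonds (phenol + secondary alcohol); then both bonds of the dihydropyran ring of the furo[2,3-b]chromene ketal (ArCH2–CH and ArO–C ketal) by a retro hetero-Diels–Alder to an o-quinone methide and (S)-2,4-dimethyl-4,5-dihydrofuran; then the aryl–CHO and aryl–chain bonds.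
- Forward: chain attached by B-alkyl Suzuki coupling → formylation of the symmetric resorcinol → o-quinone methide [4+2] (pyran ring formed onto the furan ring) → 14-membered carbonate → photochemical ring contraction to the 12-membered lactone → O-methylation.
- Stereochemistry: the lactone carbinol (R) comes from (R)-propylene oxide; the furan CH(CH3) from an Evans propargylation; the ring-fusion CH and the ketal carbon from the suprafacial cycloaddition anti to that methyl.

Key step: step 13

Remark: compounds 1, 2, 8, 9 and 13 are taken as purchasable, and the cis ring fusion of the bicyclic ketal is taken as the only fusion a suprafacial cycloaddition can give.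

**Route**

Step 1
Reactants: 1 (R)-4-benzyl-3-propanoyl-1,3-oxazolidin-2-one; 2 3-bromoprop-1-yne
Product: 4 (R)-4-benzyl-3-[(S)-2-methylpent-4-ynoyl]-1,3-oxazolidin-2-one, via sodium Z-enolate 3 (not isolated)
Conditions: NaHMDS, THF, −78 °C; then 2, −78 → −40 °C
Reagents that add atoms: none
Why: Evans asymmetric alkylation, in which the chelated sodium Z-enolate should be alkylated on the face opposite the C4 benzyl group, setting the (S)-methyl center that later becomes the furan CH(CH3).

Step 2
Reactants: 4 (R)-4-benzyl-3-[(S)-2-methylpent-4-ynoyl]-1,3-oxazolidin-2-one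
Product: 5 (S)-2-methylpent-4-yn-1-ol
Conditions: LiBH4, MeOH (1 equiv), Et2O, 0 °C
Reagents that add atoms: none
Why: Reductive cleavage of the N-acyl oxazolidinone with LiBH4 should give the primary alcohol and free the auxiliary without touching the stereocenter or the terminal alkyne.

Step 3
Reactants: 5 (S)-2-methylpent-4-yn-1-ol
Product: 7 (S)-2,4-dimethyl-4,5-dihydrofuran, via exocyclic enol ether 6 (not isolated)
Conditions: NaNH2 (cat.), neat, 110–130 °C, product distilled out
Reagents that add atoms: none
Why: Base-catalysed cycloisomerisation of a pent-4-yn-1-ol (5-exo-dig alkoxide addition, then base-mediated shift of the exocyclic double bond into the ring) should give the volatile endocyclic enol ether, the stereocenter lying outside the reacting atoms.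

Step 4
Reactants: 8 6-bromohex-1-ene; 9 (R)-2-methyloxirane
Product: 12 (R)-non-8-en-2-yl acetate, via hex-5-enylmagnesium bromide 10 (not isolated), via bromomagnesium alkoxide 11 (not isolated)
Conditions: Mg, THF, rt; CuI (10 mol %), 9, −30 → 0 °C; then Ac2O, DMAP (cat.), 0 °C → rt
Reagents that add atoms: acetic anhydride CC(=O)OC(C)=O
Why: Copper-catalysed Grignard opening of the epoxide at its CH2 terminus keeps the (R) carbinol center, and the magnesium alkoxide should be acetylated in the same flask to protect the alcohol for steps 5–10.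

Step 5
Reactants: 12 (R)-non-8-en-2-yl acetate; 13 1,3-bis(benzyloxy)-5-bromobenzene
Product: 15 (R)-9-[3,5-bis(benzyloxy)phenyl]nonan-2-yl acetate, via B-alkyl-9-BBN 14 (not isolated)
Conditions: 9-BBN, THF, rt; then 13, PdCl2(dppf) (3 mol %), K3PO4 (aq), DMF, 50 °C
Reagents that add atoms: none
Why: B-alkyl Suzuki–Miyaura coupling, in which anti-Markovnikov hydroboration gives the primary alkylborane that should couple with the aryl bromide while the acetate and benzyl ethers stay intact.

Step 6
Reactants: 15 (R)-9-[3,5-bis(benzyloxy)phenyl]nonan-2-yl acetate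
Product: 16 (R)-9-(3,5-dihydroxyphenyl)nonan-2-yl acetate
Conditions: H2 (1 atm), 10 % Pd/C, EtOAc/EtOH, rt
Reagents that add atoms: none
Why: Hydrogenolysis of both benzyl ethers over Pd/C should free the symmetric resorcinol without affecting the acetate.

Step 7
Reactants: 16 (R)-9-(3,5-dihydroxyphenyl)nonan-2-yl acetate
Product: 18 (R)-9-(2-formyl-3,5-dihydroxyphenyl)nonan-2-yl acetate, via aryl iminium chloride 17 (not isolated)
Conditions: POCl3, DMF, 0 °C → rt; then H2O, 50 °C
Reagents that add atoms: N,N-dimethylformamide CN(C)C=O; water O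
Why: Vilsmeier–Haack formylation of a 5-alkylresorcinol should occur at the ring CH beside the chain (para to one OH, ortho to the other), and since the two such positions of 16 are equivalent a single aldehyde should result, which also tells the two phenols apart.

Step 8
Reactants: 18 (R)-9-(2-formyl-3,5-dihydroxyphenyl)nonan-2-yl acetate
Product: 19 (R)-9-[5-(tert-butyldimethylsilyloxy)-2-formyl-3-hydroxyphenyl]nonan-2-yl acetate
Conditions: TBSCl (1.05 equiv), imidazole, CH2Cl2, 0 °C
Reagents that add atoms: tert-butyldimethylsilyl chloride CC(C)(C)[Si](C)(C)Cl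
Why: Selective silylation, because the OH para to the aldehyde is free and more acidic while the ortho OH is held in a hydrogen bond to the carbonyl, so one equivalent of TBSCl should cap only the para oxygen.

Step 9
Reactants: 19 (R)-9-[5-(tert-butyldimethylsilyloxy)-2-formyl-3-hydroxyphenyl]nonan-2-yl acetate
Product: 21 (R)-9-[5-(tert-butyldimethylsilyloxy)-3-hydroxy-2-(morpholin-4-ylmethyl)phenyl]nonan-2-yl acetate, via morpholine iminium zwitterion 20 (not isolated)
Conditions: morpholine, NaBH(OAc)3, AcOH (cat.), ClCH2CH2Cl, rt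
Reagents that add atoms: morpholine C1COCCN1
Why: Reductive amination of the salicylaldehyde should give the phenolic Mannich base with the CH2N exactly where the aldehyde stood, an established o-quinone methide precursor.

Step 10
Reactants: 21 (R)-9-[5-(tert-butyldimethylsilyloxy)-3-hydroxy-2-(morpholin-4-ylmethyl)phenyl]nonan-2-yl acetate; 7 (S)-2,4-dimethyl-4,5-dihydrofuran
Product: 24 (R)-9-[(3S,3aS,9aS)-7-(tert-butyldimethylsilyloxy)-3,9a-dimethyl-2,3,3a,9a-tetrahydro-4H-furo[2,3-b]chromen-5-yl]nonan-2-yl acetate, via N-methylmorpholinium iodide 22 (not isolated), via o-quinone methide 23 (not isolated)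
Conditions: MeI, 7 (3 equiv), benzene, 80 °C, sealed tube
Reagents that add atoms: none
Why: N-Methylation followed by thermal loss of N-methylmorpholine hydroiodide should give the o-quinone methide, which undergoes an inverse-electron-demand hetero-Diels–Alder reaction with the enol ether (CH2 to the β-carbon, O to the α-carbon) suprafacially and anti to the ring methyl, so the ring fusion is cis and CH2Ar ends up trans to CH3, which fixes the ring-fusion CH and the ketal carbon.

Step 11
Reactants: 24 (R)-9-[(3S,3aS,9aS)-7-(tert-butyldimethylsilyloxy)-3,9a-dimethyl-2,3,3a,9a-tetrahydro-4H-furo[2,3-b]chromen-5-yl]nonan-2-yl acetate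
Product: 25 (3S,3aS,9aS)-5-[(8R)-8-hydroxynonyl]-3,9a-dimethyl-2,3,3a,9a-tetrahydro-4H-furo[2,3-b]chromen-7-ol
Conditions: K2CO3, MeOH, rt → 40 °C, N2
Reagents that add atoms: none
Why: Base-mediated methanolysis should cleave the aryl silyl ether and the acetate together, while the mixed ketal is stable to base.

Step 12
Reactants: 25 (3S,3aS,9aS)-5-[(8R)-8-hydroxynonyl]-3,9a-dimethyl-2,3,3a,9a-tetrahydro-4H-furo[2,3-b]chromen-7-ol
Product: 27 14-membered cyclic carbonate joining O-7 of the furochromene to the (R)-carbinol oxygen of the nonyl chain, via aryl 4-nitrophenyl carbonate 26 (not isolated)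
Conditions: 4-O2NC6H4OCOCl (1.05 equiv), i-Pr2NEt, CH2Cl2, −40 °C; then slow addition to DMAP, toluene, 80 °C (1 mM)
Reagents that add atoms: 4-nitrophenyl chloroformate O=C(Cl)Oc1ccc(cc1)[N+](=O)[O-]
Why: The phenol should be acylated selectively under amine base at low temperature, and DMAP-catalysed transcarbonation by the tethered secondary alcohol under high dilution should expel 4-nitrophenoxide (the better leaving group) and close the macrocyclic carbonate with the carbinol configuration untouched.

Step 13
Reactants: 27 14-membered cyclic carbonate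
Product: 29 O-demethyl-lasiodiplactone A (12-membered lactone with a free phenol ortho to the lactone carbonyl), via cyclohexa-2,4-dienone 28 (not isolated)
Conditions: hν (254 nm), degassed MeCN (2 mM), quartz, rt
Reagents that add atoms: none
Why: Photo-Fries rearrangement: excitation of the aryl carbonate should cleave the ArO–C(=O) bond homolytically to a singlet phenoxyl/alkoxycarbonyl radical pair that cannot separate because the nonyl chain ties the acyl radical to the ring, and the pair recombines at the ring carbon ortho to the oxygen to give dienone 28, which enolises to the hydrogen-bonded salicylate 29. The closest known reactions are the photo-Fries rearrangement of aryl carbonates to salicylate esters and the ring-contracting photo-Fries rearrangement of macrocyclic aryl esters. The 12-membered lactone is closed by this radical recombination as a formal 1,3 O→C shift, a two-atom contraction of the 14-membered carbonate, so no bimolecular macrocyclisation and no esterification of a di-ortho-substituted benzoic acid is needed. No stereocenter is formed (the sp3 carbon of 28 is lost on enolisation), and the carbinol center is untouched because its C–O bond is not broken. The selectivity needed is attack at the ortho CH next to the chain, not at the CH between the two oxygens and not loss of CO2: the para position carries the ring CH2, recombination at the other ortho carbon would need a strained ten-atom para bridge, and recombination within the tethered pair should outrun decarboxylation of a secondary alkoxycarbonyl radical. The product absorbs at longer wavelength and can dissipate energy by excited-state proton transfer, so it should survive further irradiation.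

Step 14
Reactants: 29 O-demethyl-lasiodiplactone A
Product: 30 lasiodiplactone A
Conditions: MeI, K2CO3, acetone, 50 °C
Reagents that add atoms: iodomethane CI
Why: Williamson O-methylation of the only acidic OH should give the target, the ketal and the lactone being stable to carbonate base.

**Compound list**

1 | (R)-4-benzyl-3-propanoyl-1,3-oxazolidin-2-one | CCC(=O)N1[C@H](Cc2ccccc2)COC1=O | starting material
2 | 3-bromoprop-1-yne | C#CCBr | starting material
3 | sodium (Z)-enolate of 1 | C/C=C(\[O-])N1[C@H](Cc2ccccc2)COC1=O.[Na+] | intermediate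
4 | (R)-4-benzyl-3-[(S)-2-methylpent-4-ynoyl]-1,3-oxazolidin-2-one | C#CC[C@H](C)C(=O)N1[C@H](Cc2ccccc2)COC1=O | intermediate
5 | (S)-2-methylpent-4-yn-1-ol | C#CC[C@H](C)CO | intermediate
6 | (S)-4-methyl-2-methylidenetetrahydrofuran | C=C1C[C@H](C)CO1 | intermediate
7 | (S)-2,4-dimethyl-4,5-dihydrofuran [(3S)-3,5-dimethyl-2,3-dihydrofuran] | CC1=C[C@H](C)CO1 | intermediate
8 | 6-bromohex-1-ene | C=CCCCCBr | starting material
9 | (R)-2-methyloxirane | C[C@@H]1CO1 | starting material
10 | hex-5-en-1-ylmagnesium bromide | C=CCCCC[Mg]Br | intermediate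
11 | bromomagnesium (R)-non-8-en-2-olate | C[C@@H](O[Mg]Br)CCCCCC=C | intermediate
12 | (R)-non-8-en-2-yl acetate | C[C@@H](OC(C)=O)CCCCCC=C | intermediate
13 | 1,3-bis(benzyloxy)-5-bromobenzene | Brc1cc(OCc2ccccc2)cc(OCc2ccccc2)c1 | starting material
14 | 9-[(8R)-8-acetoxynonyl]-9-borabicyclo[3.3.1]nonane | C[C@@H](OC(C)=O)CCCCCCCB1C2CCCC1CCC2 | intermediate
15 | (R)-9-[3,5-bis(benzyloxy)phenyl]nonan-2-yl acetate | C[C@@H](OC(C)=O)CCCCCCCc1cc(OCc2ccccc2)cc(OCc2ccccc2)c1 | intermediate
16 | (R)-9-(3,5-dihydroxyphenyl)nonan-2-yl acetate | C[C@@H](OC(C)=O)CCCCCCCc1cc(O)cc(O)c1 | intermediate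
17 | N,N-dimethyl iminium chloride of aldehyde 18 | C[C@@H](OC(C)=O)CCCCCCCc1cc(O)cc(O)c1C=[N+](C)C.[Cl-] | intermediate
18 | (R)-9-(2-formyl-3,5-dihydroxyphenyl)nonan-2-yl acetate | C[C@@H](OC(C)=O)CCCCCCCc1cc(O)cc(O)c1C=O | intermediate
19 | (R)-9-[5-(tert-butyldimethylsilyloxy)-2-formyl-3-hydroxyphenyl]nonan-2-yl acetate | C[C@@H](OC(C)=O)CCCCCCCc1cc(O[Si](C)(C)C(C)(C)C)cc(O)c1C=O | intermediate
20 | morpholin-4-ium-4-ylidene phenolate (iminium zwitterion of 19) | C[C@@H](OC(C)=O)CCCCCCCc1cc(O[Si](C)(C)C(C)(C)C)cc([O-])c1C=[N+]1CCOCC1 | intermediate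
21 | (R)-9-[5-(tert-butyldimethylsilyloxy)-3-hydroxy-2-(morpholin-4-ylmethyl)phenyl]nonan-2-yl acetate | C[C@@H](OC(C)=O)CCCCCCCc1cc(O[Si](C)(C)C(C)(C)C)cc(O)c1CN1CCOCC1 | intermediate
22 | N-methylmorpholinium iodide of 21 | C[C@@H](OC(C)=O)CCCCCCCc1cc(O[Si](C)(C)C(C)(C)C)cc(O)c1C[N+]1(C)CCOCC1.[I-] | intermediate
23 | o-quinone methide (6-methylidenecyclohexa-2,4-dienone carrying the silyloxy group and the acetoxynonyl chain) | C[C@@H](OC(C)=O)CCCCCCCC1=CC(O[Si](C)(C)C(C)(C)C)=CC(=O)C1=C | intermediate
24 | (R)-9-[(3S,3aS,9aS)-7-(tert-butyldimethylsilyloxy)-3,9a-dimethyl-2,3,3a,9a-tetrahydro-4H-furo[2,3-b]chromen-5-yl]nonan-2-yl acetate (cis-fused ketal, 3-methyl trans to C4) | C[C@@H](OC(C)=O)CCCCCCCc1cc(O[Si](C)(C)C(C)(C)C)cc2c1C[C@H]1[C@H](C)CO[C@@]1(C)O2 | intermediate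
25 | (3S,3aS,9aS)-5-[(8R)-8-hydroxynonyl]-3,9a-dimethyl-2,3,3a,9a-tetrahydro-4H-furo[2,3-b]chromen-7-ol | C[C@@H](O)CCCCCCCc1cc(O)cc2c1C[C@H]1[C@H](C)CO[C@@]1(C)O2 | intermediate
26 | 4-nitrophenyl carbonate of the phenol of 25 | C[C@@H](O)CCCCCCCc1cc(OC(=O)Oc3ccc(cc3)[N+](=O)[O-])cc2c1C[C@H]1[C@H](C)CO[C@@]1(C)O2 | intermediate
27 | 14-membered cyclic aryl alkyl carbonate (O-7 of the furochromene–C(=O)–O–(R)-CH(CH3)(CH2)7–C-5) | C[C@@H]1CCCCCCCc2cc(OC(=O)O1)cc3c2C[C@H]2[C@H](C)CO[C@@]2(C)O3 | intermediate
28 | cyclohexa-2,4-dienone tautomer of 29 (sp3 ring carbon bearing H and the lactone carbonyl) | O=C1C=C2C(=C3C1C(=O)O[C@H](C)CCCCCCC3)C[C@H]1[C@H](C)CO[C@@]1(C)O2 | intermediate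
29 | O-demethyl-lasiodiplactone A | Oc1cc2c(c3c1C(=O)O[C@H](C)CCCCCCC3)C[C@H]1[C@H](C)CO[C@@]1(C)O2 | intermediate
30 | lasiodiplactone A | COc1cc2c(c3c1C(=O)O[C@H](C)CCCCCCC3)C[C@H]1[C@H](C)CO[C@@]1(C)O2 | target

**Summary**

Total steps: 14. Longest linear sequence: 11 steps (steps 4–14); steps 1–3 make the dihydrofuran 7 for the convergent step 10.

Steps most likely to fail:

1. Step 13. The excited carbonate may simply return to 27, lose CO2 to give a ring-contracted aryl ether, or rearrange with low conversion because the product filters the light. Fallback (from 25, back at 30): 25 would be brominated with NBS (MeCN, −20 °C) at the ring CH between the chain and the free OH, para to the ketal oxygen, to give the bromophenol F1. MeI/K2CO3 would give the bromo methyl ether F2. A palladium-catalysed carbonylative macrolactonisation (Pd(OAc)2, Xantphos, CO 1 atm, Et3N, toluene, 100 °C, slow addition) would then insert CO between the aryl carbon and the tethered (R)-alcohol and give 30 directly, with no carbonate ring, no photochemistry and no final methylation.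

2. Step 12. Acylation may not discriminate fully between phenol and alcohol, and the transcarbonation may oligomerise instead of closing the 14-membered ring. Fallback (from 24, back at 27), with the roles of the two oxygens reversed: DIBAL-H (CH2Cl2, −78 °C) would remove only the acetate of 24 to give the silyl ether alcohol F3. 4-Nitrophenyl chloroformate/pyridine would convert the secondary alcohol into the alkyl 4-nitrophenyl carbonate F4. Slow addition of F4 to CsF in MeCN at high dilution would unmask the phenoxide at low stationary concentration, and it should close onto the activated carbonate to give 27.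

3. Step 10. The cycloaddition may show poor facial selectivity, or the quinone methide may self-condense faster than it is trapped. Fallback (from 19, back at 25), with both centers set by substrate-controlled lactone alkylation:
   - TBSOTf/2,6-lutidine would give the bis-silyl aldehyde F5.
   - NaBH4 would give the benzylic alcohol F6, and CBr4/PPh3 the benzylic bromide F7.
   - The lithium enolate of purchasable (S)-4-methyldihydrofuran-2(3H)-one (LDA, THF, −78 °C) would be alkylated by F7 anti to the β-methyl group to give the trans lactone F8.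
   - MeLi (excess, −78 °C) would add once to the lactone and cleave the acetate to give the methyl lactol F9.
   - TBAF followed by PPTS would remove both silyl groups and close the cis-fused ketal with the ortho phenol, giving 25.

Further compounds
F1 | step 13 | (3S,3aS,9aS)-6-bromo-5-[(8R)-8-hydroxynonyl]-3,9a-dimethyl-2,3,3a,9a-tetrahydro-4H-furo[2,3-b]chromen-7-ol | C[C@@H](O)CCCCCCCc1c(Br)c(O)cc2c1C[C@H]1[C@H](C)CO[C@@]1(C)O2
F2 | step 13 | (R)-9-[(3S,3aS,9aS)-6-bromo-7-methoxy-3,9a-dimethyl-2,3,3a,9a-tetrahydro-4H-furo[2,3-b]chromen-5-yl]nonan-2-ol | C[C@@H](O)CCCCCCCc1c(Br)c(OC)cc2c1C[C@H]1[C@H](C)CO[C@@]1(C)O2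
F3 | step 12 | (R)-9-[(3S,3aS,9aS)-7-(tert-butyldimethylsilyloxy)-3,9a-dimethyl-2,3,3a,9a-tetrahydro-4H-furo[2,3-b]chromen-5-yl]nonan-2-ol | C[C@@H](O)CCCCCCCc1cc(O[Si](C)(C)C(C)(C)C)cc2c1C[C@H]1[C@H](C)CO[C@@]1(C)O2
F4 | step 12 | 4-nitrophenyl carbonate of the secondary alcohol of F3 | C[C@@H](OC(=O)Oc1ccc(cc1)[N+](=O)[O-])CCCCCCCc1cc(O[Si](C)(C)C(C)(C)C)cc2c1C[C@H]1[C@H](C)CO[C@@]1(C)O2
F5 | step 10 | (R)-9-[3,5-bis(tert-butyldimethylsilyloxy)-2-formylphenyl]nonan-2-yl acetate | C[C@@H](OC(C)=O)CCCCCCCc1cc(O[Si](C)(C)C(C)(C)C)cc(O[Si](C)(C)C(C)(C)C)c1C=O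
F6 | step 10 | (R)-9-[3,5-bis(tert-butyldimethylsilyloxy)-2-(hydroxymethyl)phenyl]nonan-2-yl acetate | C[C@@H](OC(C)=O)CCCCCCCc1cc(O[Si](C)(C)C(C)(C)C)cc(O[Si](C)(C)C(C)(C)C)c1CO
F7 | step 10 | (R)-9-[2-(bromomethyl)-3,5-bis(tert-butyldimethylsilyloxy)phenyl]nonan-2-yl acetate | C[C@@H](OC(C)=O)CCCCCCCc1cc(O[Si](C)(C)C(C)(C)C)cc(O[Si](C)(C)C(C)(C)C)c1CBr
F8 | step 10 | trans-α-benzylated (3S,4S)-4-methyl-γ-butyrolactone carrying the bis-silyloxy aryl group and the acetoxynonyl chain | C[C@@H](OC(C)=O)CCCCCCCc1cc(O[Si](C)(C)C(C)(C)C)cc(O[Si](C)(C)C(C)(C)C)c1C[C@H]1[C@H](C)COC1=O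
F9 | step 10 | 2-methyl lactol (hemiketal) from F8 with the free (R)-secondary alcohol | C[C@@H](O)CCCCCCCc1cc(O[Si](C)(C)C(C)(C)C)cc(O[Si](C)(C)C(C)(C)C)c1C[C@H]1[C@H](C)COC1(C)O
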